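The readings were computed with constants of no real substance; scatter was added.

**Quick number.** Colleague, you ask what the 2.0 M flask holds at 6.0 min, and your hunch is to read the percent straight off the autumn run. I carry a concentration over instead.

| setting | summer | autumn | flask |
|---|---|---|---|
| G | 2 M | 1.3 M | 2.0 M |
| remark | the very flask that is asked about, followed so far | run made earlier |  |
| time |  |  | 6.0 min |

summer run (percent of the G charged)

| time / s | X / % |
|---|---|
| 10.0 | 0 |
| 20.0 | 0.5 |
| 30.0 | 1.9 |

autumn run (percent of the G charged)

| time / min | X / % |
|---|---|
| 1.00 | 4.5 |
| 2.00 | 9.1 |
| 3.00 | 14.1 |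
| 4.00 | 17.6 |
| 5.00 | 21.4 |
| 6.00 | 23.4 |

(standard deviation of a reading: 0.5 percentage points)

- solid, in amounts per volume of the solution: G
- at the start none of G is in solution

* X at 6.0 min, in percent of the G charged
* the change that raises the amount of X at 6.0 min, in percent of the G charged most ("none" if none brings more than 2 percentage points) (blue / grey / none)
* amount of X at 6.0 min, in percent of the G charged, after grey

- blue: doubling the dissolution coefficient of G, all else as stated
- grey: doubling the solubility of G, all else as stated

**The rule.** I assume that while solid remains, the solution doesn't feel how much lies under it: zero order in the solid. Autumn's 23.4% of 1.3 M is 0.304 M, and this delivered concentration, the c_X I expect at 6.0 min from a charge with solid present, time and all else held, is what I carry.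

**In logarithms.** Percent against charge then has slope minus one, so going from 1.3 M to 2.0 M takes off 0.187 of a decade, and I commit to 15.2%. Autumn's first reading, scaled to 30.0 s and put on 2 M, gives 1.46%; summer reads 1.9%, a gap smaller than the scatter. Neither run varies the dissolution coefficient of G (blue) or its solubility (grey), so I pick grey on judgement; if grey doubles the delivered concentration, my figure doubles to 30.4%, and that is my estimate for it.

**The forecast.** The forecast says 23%, grey, and 41% after it, holding that “percent conversion looks roughly independent of charge”, which parts from my reckoning.

**The result.** The flask gives 15.7%; grey gains 9 percentage points against 5.3 points for blue, and reaches 24.7%. The scheme is: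

    Z → X (k = 0.0481 /s)
    Z + X → J (k = 0.0546 /M/s)
    G ⇌ Z, rate k3*(cs3 - [Z]) while solid is left; crystals form when [Z] > cs3 (solubility = 0.0710 M, k = 0.0278 /s)
    2 Z → Q (k = 0.0104 /M/s)

At 6.00 min solid G still stands at 75.7% of the charge, and the flask's c_X is 0.314 M. My 0.304 M on the 0.80 M neighbour flask gives 38.0%, and that flask holds 39.2% of X, with solid G at 39.2%.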